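## Retrosynthetic overview

1. Target 20 ⇐ oxirane closure last: the tertiary C1–OH displaces a C6 mesylate with inversion, on a cyclohexene that already carries C7–OBz, C3–OBz and C2–OAc.
2. Cyclohexene ⇐ acid 12 ⇐ Ireland–Claisen ring contraction of δ-lactone 9, which forms C1–C6 and C4=C5 and breaks the C4–O bond; the ring oxygen leaves on C7.
3. Feature used: C1, the quaternary oxirane carbon, bears an oxygen and the carboxyl-level carbon C7, and C4=C5–C6(O) is an oxygenated allyl unit of the six-membered ring. A C7 ketene acetal on C1 whose ester oxygen sits on C4, together with an (E)-enol ether C5=C6, is therefore a [3,3] array across a δ-lactone.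
4. 9 ⇐ L-gulono-1,4-lactone, which supplies C2, C3 and the controlling C4 centre: acetonide protection, amide ring opening with O-4 silylation, relactonisation on O-5, C6 oxidation, (E)-boryl-olefination, Cu-mediated etherification.
5. Ring order: carbocycle (step 7), then oxirane (step 14).

Key step: step 7

Remarks on the chemistry:
- Target numbering: C1 quaternary oxirane carbon, C2 CH–OAc, C3 CH–OBz, C4=C5, C6 oxirane CH, C7 CH2OBz. Compounds 1–9 carry L-gulonic acid numbering; sugar C1, C2, C3, C4, C5, C6, C7 become target C7, C1, C2, C3, C4, C5, C6.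
- The lactone α- and β-oxygens (target O1/O2) are carried as a cis-fused isopropylidene acetal and target O3 as a TBS ether. The acetal blocks β-elimination from the enolate, keeps the alkenyl group axial, comes directly from the natural acetonide pattern of the sugar, and lets O2 and O3 be acylated differently at the end.
- The (E)-enol ether is made stereospecifically (boryl-olefination, then Cu-mediated C–O coupling), because the (Z)-isomer would give the cis C1–O/C6–O relation, which cannot close to the oxirane.
- Abbreviations: TBS = tert-butyldimethylsilyl, PMB = 4-methoxybenzyl, Bpin = 4,4,5,5-tetramethyl-1,3,2-dioxaborolan-2-yl.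

## Route

Step 1
Reactants: 1 L-gulono-1,4-lactone
Product: 2 2,3:5,6-di-O-isopropylidene-L-gulono-1,4-lactone
Conditions: 2,2-dimethoxypropane, TsOH·H2O (cat.), acetone, rt
Reagents that add atoms: 2,2-dimethoxypropane, COC(C)(C)OC
Why: Acid-catalysed isopropylidene acetal formation (transacetalisation) should protect the cis-2,3-diol on the ring and the terminal 5,6-diol, the usual pattern for this lactone, without touching a stereocentre.

Step 2
Reactants: 2 2,3:5,6-di-O-isopropylidene-L-gulono-1,4-lactone
Product: 4 4-O-TBS-N-methoxy-N-methyl-2,3:5,6-di-O-isopropylidene-L-gulonamide, via 4-hydroxy amide 3 (not isolated)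
Conditions: 1. MeNH(OMe)·HCl, AlMe3, CH2Cl2, 0 °C → rt; 2. (crude 3) TBSOTf, 2,6-lutidine, CH2Cl2, 0 °C → rt
Reagents that add atoms: N,O-dimethylhydroxylamine hydrochloride, CNOC.Cl; tert-butyldimethylsilyl trifluoromethanesulfonate, CC(C)(C)[Si](C)(C)OS(=O)(=O)C(F)(F)F
Why: Aluminium-amide aminolysis of the γ-lactone (Weinreb amide formation) opens the ring and the freed O-4 is silylated at once (silyl triflate/lutidine), so that O-4 stays blocked when the carboxyl group is later returned to O-5; no stereocentre is affected.

Step 3
Reactants: 4 4-O-TBS-N-methoxy-N-methyl-2,3:5,6-di-O-isopropylidene-L-gulonamide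
Product: 6 4-O-TBS-2,3-O-isopropylidene-L-gulono-1,5-lactone (free 6-OH), via 5,6-diol amide 5 (not isolated)
Conditions: AcOH/H2O (4:1), 40 °C; concentrate; PPTS (cat.), toluene, 50 °C
Reagents that add atoms: none
Why: Mild acid hydrolysis should remove the terminal isopropylidene acetal faster than the 2,3-acetal, which is deactivated by the neighbouring carbonyl group, and the δ-hydroxy N-methoxy-N-methylamide then lactonises under acid catalysis (intramolecular acyl substitution) on O-5, since O-4 is silylated and closure on O-6 would give a seven-membered ring; C5 keeps its configuration.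

Step 4
Reactants: 6 4-O-TBS-2,3-O-isopropylidene-L-gulono-1,5-lactone
Product: 7 6-aldehydo-4-O-TBS-2,3-O-isopropylidene-L-gulono-1,5-lactone (C6 aldehyde)
Conditions: Dess–Martin periodinane, NaHCO3, CH2Cl2, 0 °C → rt; used crude
Reagents that add atoms: none
Why: Dess–Martin oxidation of the primary alcohol under buffered, non-basic conditions should give the aldehyde without epimerising the adjacent C5 centre.

Step 5
Reactants: 7 6-aldehydo-4-O-TBS-2,3-O-isopropylidene-L-gulono-1,5-lactone
Product: 8 4-O-TBS-2,3-O-isopropylidene L-gulo 1,5-lactone carrying an (E)-2-(Bpin)vinyl group on C5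
Conditions: Cl2CHBpin, CrCl2, LiI, THF, rt
Reagents that add atoms: 2-(dichloromethyl)-4,4,5,5-tetramethyl-1,3,2-dioxaborolane, ClC(Cl)B1OC(C)(C)C(C)(C)O1
Why: Chromium(II)-mediated boryl-olefination of the aldehyde (Takai-type olefination with a geminal dichromium reagent) is non-basic, tolerates the lactone and should give the (E)-alkenylboronate with high selectivity, which fixes the alkene geometry that later sets C6.

Step 6
Reactants: 8 (E)-alkenylboronate lactone
Product: 9 4-O-TBS-2,3-O-isopropylidene L-gulo 1,5-lactone carrying an (E)-2-(4-methoxybenzyloxy)vinyl group on C5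
Conditions: 4-MeOC6H4CH2OH (excess), Cu(OAc)2, Et3N, 4 Å MS, CH2Cl2, air, rt; chromatography on Et3N-treated silica
Reagents that add atoms: 4-methoxybenzyl alcohol, COc1ccc(CO)cc1
Why: Copper(II)-promoted oxidative coupling of the alkenylboronate with the alcohol (Chan–Lam-type etherification) should exchange boron for the 4-methoxybenzyloxy group with retention of the (E) geometry, under near-neutral conditions that the allylic lactone should survive.

Step 7
Reactants: 9 (E)-alkoxyvinyl δ-lactone
Product: 12 cyclohex-4-ene-1-carboxylic acid with trans-fused 1,2-O-isopropylidene acetal plus 3-OTBS plus 6-OPMB (C7 cis to the C2 and C6 oxygens; trans to the C1 and C3 oxygens), via silyl ketene acetal 10 (not isolated), via trimethylsilyl ester 11 (not isolated)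
Conditions: LDA, TMSCl/Et3N, THF, −78 °C → rt; toluene, 90 °C; K2CO3, MeOH/H2O, 0 °C; cold citric acid to pH 3–4
Reagents that add atoms: none
Why: LDA removes the only α-proton of 9 (on target C1) and in-situ silylation gives the cyclic O-silyl ketene acetal 10, whose array C1=C7(OSi)–O–C4–C5=C6 (target numbering) rearranges by a concerted suprafacial [3,3] shift to silyl ester 11, hydrolysed to 12 on work-up; the closest known reaction type is the Ireland–Claisen rearrangement of lactone silyl ketene acetals that carry an alkenyl group on the carbinol carbon (lactone-to-carbocycle ring contraction). The cyclohexene is closed by C–C bond formation between the ketene acetal carbon C1 and the enol-ether terminus C6 while the C4–O bond of the lactone breaks, and because both termini are bridged by the C2–C3 unit the shift must run through a boat, bicyclo[2.2.2]-like transition state. The quaternary centre C1 is controlled by the configuration of the carbinol carbon C4: the alkenyl group can bond only to the ketene acetal face on which it stands, which places C7 cis to the C2 oxygen and trans to the C3 oxygen. The C6 centre is controlled by the (E)-enol ether, whose oxygen is held in the boat on the side of C7 and anti to the C1 oxygen, the trans C1–O/C6–O relation that the oxirane closure needs. The step needs enolisation without β-elimination of the C2 oxygen and a conformer with the alkenyl group axial; the cis-fused isopropylidene ring on O1/O2 should secure both, since it keeps the C2–O bond near the nodal plane of the enolate and holds the C2 and C3 oxygens pseudo-equatorial, so that the C4 alkenyl group, cis to the C3 oxygen, is axial.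

Step 8
Reactants: 12 cyclohexene carboxylic acid
Product: 13 primary alcohol (C7–OH) with 1,2-O-isopropylidene acetal plus 3-OTBS plus 6-OPMB
Conditions: LiAlH4, THF, 0 °C → 50 °C
Reagents that add atoms: none
Why: Lithium aluminium hydride reduces the hindered carboxylic acid to the primary alcohol (hydride reduction) while the ethers, the acetal and the isolated alkene stay intact.

Step 9
Reactants: 13 C7 alcohol
Product: 14 diol (C7–OH and C3–OH) with 1,2-O-isopropylidene acetal plus 6-OPMB
Conditions: TBAF, THF, rt
Reagents that add atoms: none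
Why: Fluoride-mediated desilylation frees the allylic C3 hydroxyl; the acetal and the 4-methoxybenzyl ether are stable to fluoride.

Step 10
Reactants: 14 diol
Product: 15 C7/C3 dibenzoate with 1,2-O-isopropylidene acetal plus 6-OPMB
Conditions: BzCl, pyridine, DMAP (cat.), CH2Cl2, 0 °C → rt
Reagents that add atoms: benzoyl chloride, O=C(Cl)c1ccccc1
Why: Pyridine/DMAP-mediated acylation benzoylates both free hydroxyls (C7 primary, C3 allylic secondary), which are the two benzoate positions of the target, so no selectivity between hydroxyls is needed.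

Step 11
Reactants: 15 dibenzoate acetonide
Product: 16 C1,C2-diol with C7/C3 dibenzoate plus 6-OPMB
Conditions: AcOH/H2O (4:1), 45 °C
Reagents that add atoms: none
Why: Acid hydrolysis of the strained trans-fused isopropylidene acetal (cleavage at the acetal carbon, so C1 and C2 keep their configuration) should be faster than loss of the 4-methoxybenzyl ether or benzoate migration, and frees the tertiary C1 and secondary C2 hydroxyls.

Step 12
Reactants: 16 C1,C2-diol
Product: 17 C2 acetate with free tertiary C1–OH plus C7/C3 dibenzoate plus 6-OPMB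
Conditions: Ac2O, pyridine, DMAP (cat.), CH2Cl2, 0 °C
Reagents that add atoms: acetic anhydride, CC(=O)OC(C)=O
Why: Mild acetylation (chemoselective acylation) discriminates the secondary C2 hydroxyl from the tertiary C1 hydroxyl, which is not acylated, so the acetate goes to C2 only.

Step 13
Reactants: 17 C2 acetate
Product: 18 C1,C6-diol (tertiary C1–OH trans to secondary allylic C6–OH) with C2 acetate plus C7/C3 dibenzoate
Conditions: DDQ, CH2Cl2/pH 7 buffer, 0 °C
Reagents that add atoms: none
Why: Oxidative cleavage of the 4-methoxybenzyl ether with DDQ (benzylic hydride abstraction, then hydrolysis of the oxocarbenium ion) frees the allylic C6 hydroxyl without touching the esters.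

Step 14
Reactants: 18 C1,C6-diol
Product: 20 target (EANPDB:ANNO_02019; 1S,2S,3R,6S in the numbering used here), via C6 mesylate 19 (not isolated)
Conditions: Ms2O, Et3N, CH2Cl2, −20 °C; then DBU, 0 °C → rt
Reagents that add atoms: none
Why: Sulfonylation occurs only at the secondary C6 hydroxyl, and the tertiary C1 oxygen then displaces the trans-disposed mesylate in an intramolecular SN2 reaction (3-exo-tet oxirane closure) with inversion at C6, which places the oxirane oxygen trans to C7 and to the C2 acetate as the target requires.

## Compound list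

1 | L-gulono-1,4-lactone | O=C1[C@@H](O)[C@@H](O)[C@H](O1)[C@@H](O)CO | starting material
2 | 2,3:5,6-di-O-isopropylidene-L-gulono-1,4-lactone | O=C1[C@H]2OC(C)(C)O[C@H]2[C@H](O1)[C@@H]3COC(C)(C)O3 | intermediate
3 | N-methoxy-N-methyl-2,3:5,6-di-O-isopropylidene-L-gulonamide (free 4-OH) | CON(C)C(=O)[C@H]1OC(C)(C)O[C@H]1[C@H](O)[C@@H]1COC(C)(C)O1 | intermediate
4 | 4-O-TBS-N-methoxy-N-methyl-2,3:5,6-di-O-isopropylidene-L-gulonamide | CON(C)C(=O)[C@H]1OC(C)(C)O[C@H]1[C@H](O[Si](C)(C)C(C)(C)C)[C@@H]1COC(C)(C)O1 | intermediate
5 | 4-O-TBS-N-methoxy-N-methyl-2,3-O-isopropylidene-L-gulonamide (5,6-diol) | CON(C)C(=O)[C@H]1OC(C)(C)O[C@H]1[C@H](O[Si](C)(C)C(C)(C)C)[C@@H](O)CO | intermediate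
6 | 4-O-TBS-2,3-O-isopropylidene-L-gulono-1,5-lactone (free 6-OH) | O=C1[C@H]2OC(C)(C)O[C@H]2[C@H](O[Si](C)(C)C(C)(C)C)[C@H](CO)O1 | intermediate
7 | 6-aldehydo-4-O-TBS-2,3-O-isopropylidene-L-gulono-1,5-lactone | O=C1[C@H]2OC(C)(C)O[C@H]2[C@H](O[Si](C)(C)C(C)(C)C)[C@H](C=O)O1 | intermediate
8 | 4-O-TBS-2,3-O-isopropylidene L-gulo 1,5-lactone with (E)-2-(Bpin)vinyl on C5 | O=C1[C@H]2OC(C)(C)O[C@H]2[C@H](O[Si](C)(C)C(C)(C)C)[C@H](/C=C/B3OC(C)(C)C(C)(C)O3)O1 | intermediate
9 | 4-O-TBS-2,3-O-isopropylidene L-gulo 1,5-lactone with (E)-2-(4-methoxybenzyloxy)vinyl on C5 (key-step precursor) | O=C1[C@H]2OC(C)(C)O[C@H]2[C@H](O[Si](C)(C)C(C)(C)C)[C@H](/C=C/OCc3ccc(OC)cc3)O1 | intermediate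
10 | O-trimethylsilyl ketene acetal of 9 | C[Si](C)(C)OC1=C2OC(C)(C)O[C@H]2[C@H](O[Si](C)(C)C(C)(C)C)[C@H](/C=C/OCc3ccc(OC)cc3)O1 | intermediate
11 | trimethylsilyl ester of acid 12 | C[Si](C)(C)OC(=O)[C@@]12OC(C)(C)O[C@H]1[C@H](O[Si](C)(C)C(C)(C)C)C=C[C@H]2OCc1ccc(OC)cc1 | intermediate
12 | cyclohex-4-ene-1-carboxylic acid: trans-fused 1,2-O-isopropylidene acetal, 3-OTBS, 6-OPMB; C7 cis to O2 and O6, trans to O1 and O3 (key-step product) | OC(=O)[C@@]12OC(C)(C)O[C@H]1[C@H](O[Si](C)(C)C(C)(C)C)C=C[C@H]2OCc1ccc(OC)cc1 | intermediate
13 | C7 primary alcohol from 12 | OC[C@@]12OC(C)(C)O[C@H]1[C@H](O[Si](C)(C)C(C)(C)C)C=C[C@H]2OCc1ccc(OC)cc1 | intermediate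
14 | C7,C3-diol (1,2-O-isopropylidene, 6-OPMB) | OC[C@@]12OC(C)(C)O[C@H]1[C@H](O)C=C[C@H]2OCc1ccc(OC)cc1 | intermediate
15 | C7,C3-dibenzoate (1,2-O-isopropylidene, 6-OPMB) | O=C(OC[C@@]12OC(C)(C)O[C@H]1[C@H](OC(=O)c1ccccc1)C=C[C@H]2OCc1ccc(OC)cc1)c1ccccc1 | intermediate
16 | C1,C2-diol (C7,C3-dibenzoate, 6-OPMB) | O=C(OC[C@@]1(O)[C@@H](O)[C@H](OC(=O)c2ccccc2)C=C[C@H]1OCc1ccc(OC)cc1)c1ccccc1 | intermediate
17 | C2 acetate with free C1–OH (C7,C3-dibenzoate, 6-OPMB) | O=C(OC[C@@]1(O)[C@@H](OC(C)=O)[C@H](OC(=O)c2ccccc2)C=C[C@H]1OCc1ccc(OC)cc1)c1ccccc1 | intermediate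
18 | C1,C6-trans-diol (C2 acetate, C7,C3-dibenzoate) | O=C(OC[C@@]1(O)[C@@H](OC(C)=O)[C@H](OC(=O)c2ccccc2)C=C[C@H]1O)c1ccccc1 | intermediate
19 | C6 mesylate of 18 | O=C(OC[C@@]1(O)[C@@H](OC(C)=O)[C@H](OC(=O)c2ccccc2)C=C[C@H]1OS(C)(=O)=O)c1ccccc1 | intermediate
20 | EANPDB:ANNO_02019: 2-acetoxy-3-benzoyloxy-1-(benzoyloxymethyl)-1,6-epoxycyclohex-4-ene, oxirane trans to C7 and to the C2 acetate | CC(=O)O[C@H]1[C@H](OC(=O)c2ccccc2)C=C[C@@H]2O[C@@]21COC(=O)c1ccccc1 | target

## Step count and risk

Total step count: 14. Longest linear sequence: 14 steps (1 → 20).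

Steps most likely to fail:

1. Step 7 (key step). The enforced boat raises the barrier of the [3,3] shift. At the temperature needed, the ketene acetal may be lost before it rearranges, by ionisation of its alkoxyallyl C–O bond (a vinylogous acylal) or by reversion to the lactone. The fallback takes the sensitive enol ether out of the rearrangement and makes the C6–O bond afterwards. It sets out from alkenylboronate 8, which cannot ionise in this way and tolerates longer heating (LiHMDS, TMSCl, THF, −78 °C; toluene, 110 °C; aqueous work-up). By the same boat argument this should give the allylic boronate acid F1 with boron cis to the carboxyl group. Oxidation of the C–B bond with retention (NaBO3·4H2O, THF/H2O) should give the hydroxy acid F2. Double alkylation (NaH, 4-methoxybenzyl chloride, Bu4NI, DMF) should give the 4-methoxybenzyl ester ether F3, and LiAlH4 reduction of F3 returns to the route at 13.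

2. Step 6. Protodeboronation, oxidative homocoupling or transfer of acetate instead of the alkoxide may outrun C–O bond formation at the hindered alkenylboronate. The fallback reverses the roles of the partners and sets out from aldehyde 7. Takai iodo-olefination (CHI3, CrCl2, THF, 0 °C) should give the (E)-alkenyl iodide F4. Copper(I)-catalysed Ullmann-type coupling with 4-methoxybenzyl alcohol (CuI, 3,4,7,8-tetramethyl-1,10-phenanthroline, Cs2CO3, toluene, 80 °C), which retains the alkene geometry, returns to the route at 9.

3. Step 14. Acyl migration from O-2 or O-7 to the tertiary C1 alkoxide, or loss of the allylic sulfonate by SN2′ substitution or elimination, may compete with oxirane closure. The fallback avoids both the sulfonate and the free alkoxide. It sets out from diol 18 and closes the oxirane by Mitsunobu cyclodehydration (PPh3, DIAD, toluene, 0 °C → rt). The secondary C6 hydroxyl is activated as the oxyphosphonium ion and displaced by the C1 hydroxyl with inversion under neutral conditions. This returns to the route at 20 and passes through no further compound (F0).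

Further compounds

F1 | step 7 | allylic boronate acid: 12 with Bpin in place of the 4-methoxybenzyloxy group on C6 | OC(=O)[C@@]12OC(C)(C)O[C@H]1[C@H](O[Si](C)(C)C(C)(C)C)C=C[C@H]2B1OC(C)(C)C(C)(C)O1
F2 | step 7 | C6 hydroxy acid: 12 with free 6-OH | OC(=O)[C@@]12OC(C)(C)O[C@H]1[C@H](O[Si](C)(C)C(C)(C)C)C=C[C@H]2O
F3 | step 7 | 4-methoxybenzyl ester of 12 | COc1ccc(COC(=O)[C@@]23OC(C)(C)O[C@H]2[C@H](O[Si](C)(C)C(C)(C)C)C=C[C@H]3OCc2ccc(OC)cc2)cc1
F4 | step 6 | 4-O-TBS-2,3-O-isopropylidene L-gulo 1,5-lactone with (E)-2-iodovinyl on C5 | O=C1[C@H]2OC(C)(C)O[C@H]2[C@H](O[Si](C)(C)C(C)(C)C)[C@H](/C=C/I)O1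
F0 | step 14 | none | none
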